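Read at 40 h, flasks teal and grey have had equal charges and equal clocks and stand at the same −40 °C; grey differs by its first 12 h at 0 °C.

common to all: free catalyst 0.19 mM
- autumn: starting material 0.20 M; coupling partner 0.30 M; temperature −45 °C; run made earlier
- spring: starting material 0.45 M; coupling partner 0.30 M; temperature −20 °C; run made earlier
- teal: starting material 0.30 M; coupling partner 0.300 M; at −40 °C throughout; time 40 h
- grey: starting material 0.30 M; coupling partner 0.300 M; at 0 °C until 12 h, from then on at −40 °C; time 40 h

| run | time / h | product / % | starting material / % |
|---|---|---|---|
| autumn | 50.0 | 1.0 | 99.6 |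
| autumn | 96.0 | 1.8 | 98.6 |
| autumn | 144 | 2.3 | 97.2 |
| autumn | 192 | 3.0 | 96.6 |
| autumn | 240 | 4.7 | 96.2 |
| autumn | 288 | 4.2 | 95.9 |
| spring | 5.00 | 1.8 | 100.1 |
| spring | 15.0 | 3.7 | 96.0 |
| spring | 30.0 | 7.2 | 92.9 |
| spring | 60.0 | 14.0 | 85.9 |
| spring | 72.0 | 17.2 | 83.0 |

(standard deviation of a reading: 0.5 percentage points)

- the winner by amount of product, in percent of the starting material charged; "neither" if no more than 2 percentage points parts them (teal / grey / neither)
- how much product is there at the end, in percent of the starting material charged: teal
- how much product is there at the end, in percent of the starting material charged: grey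

- a reading or a percentage of product counts all its forms, free or not

Pooling the later readings, product grows by a share 1.65 × 10⁻⁴ h⁻¹ of the charge in the autumn run and 0.00236 h⁻¹ in the spring run. Conversion is low in both, and charge and temperature changed together, so the order in starting material stays open, and two chemists split over it. The first says a fixed share of the starting material reacts per hour (first order); the second says a fixed molarity does (zero order). Drawing an Arrhenius line through the two runs, the first gets an activation energy of 51.1 kJ mol⁻¹, the second 66.7 kJ mol⁻¹.

By my own reckoning, the second view gives 2.34 × 10⁻⁴ h⁻¹ for the cold rate, the share of a 0.30 M charge turned into product per hour at −40 °C. The first view gives more, 2.95 × 10⁻⁴ h⁻¹. This temperature lies between the two runs, so the views stay close: I reckon teal at 1.18% on the first and 0.937% on the second.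

They part at 0 °C, beyond the readings, where the forecast reckons that grey's 12 h give about 17% if first order and about 43% if zero order. The first chemist signs the forecast, which takes a figure between those two: grey wins, teal 1.1% (from 0.7% to 1.8%), grey 25% (from 14% to 45%), with the caution “This extrapolates beyond the measured temperatures and assumes the catalyst survives.” The second chemist holds to 43%.

The simulation gives teal 0.975% and grey 29.8%, so grey wins and the forecast stands.

    starting material + free catalyst → catalyst intermediate A (k = 330 M⁻¹ h⁻¹, Ea = 48.0 kJ mol⁻¹)
    catalyst intermediate C → free catalyst + product (k = 91.0 h⁻¹, Ea = 68.0 kJ mol⁻¹)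
    coupling partner + catalyst intermediate A → catalyst intermediate B (k = 1700 M⁻¹ h⁻¹, Ea = 36.0 kJ mol⁻¹)
    crystals ⇌ product, rate k4*(cs4 - [product]) while solid is left; crystals form when [product] > cs4 (solubility = 10.0 mM, k = 4.00 h⁻¹)
    catalyst intermediate B → catalyst intermediate C (k = 1200 h⁻¹, Ea = 77.0 kJ mol⁻¹)
    (constants at 0 °C)

The temperature programme is the main reason: teal, at 0.975%, would stand at 29.8% with grey's programme. Yet grey's cold stretch belongs to the second chemist. Grey has 70.2% of its starting material at 40 h; left until 400 h, the cold rate predicts a further 8.4 percentage points of product, and the flask adds 8.2 points. At 40.0 h, catalyst intermediate C, the resting state, holds 68.4% of grey's catalyst.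

The earlier runs and the new flask are simulated from invented constants; the scatter is artificial.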